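The constants of this flask are not on hand before it runs, so they have to be read from Wednesday's run as one time and one ratio.

- Wednesday's: substrate 20 mM; first nucleophile 30 mM; second nucleophile 100 mM; run made earlier
- flask: substrate 20 mM; first nucleophile 30.0 mM; second nucleophile 50.0 mM; time 15 d

- Wednesday's (time / d: target / %, other capture product / %, substrate / %): 0.333: 8.2, 26.2, 21.8; 0.833: 8.9, 32.4, 1.8; 2.08: 8.2, 33.1, 0; 5.00: 8.5, 32.8, 0.6

(each reading ± 0.3 percentage points)

- ratio of target to other capture product at 8.0 min
- ratio of target to other capture product at 15 d

Wednesday's substrate reading of 21.8 % at 0.333 d, taken as first order, gives a half-life of 0.152 d.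

Two chemists dispute what the ratio of target to other capture product does in time. The first holds to plain competition: the ratio stays constant through a run and follows the nucleophile charges. So Wednesday's 8.5 % against 32.8 % at 5.00 d, rescaled, gives him 0.518 at both asked times.

The second points to the 58.1 % of the charge found in neither product nor substrate. She also points to target reading 8.2 % and then 8.5 %, while other capture product climbs from 26.2 % to 32.8 %. Her view is that substrate consumes target, giving a side product that holds two substrate units, so half of the missing fraction was once target.

Put that back, divide by other capture product and by the charge ratio of first to second nucleophile, and you have the selectivity factor, the made-target ratio per unit of charge ratio: 3.82. At 8.0 min, far shorter than the half-life, hardly any substrate has reacted, so she multiplies by 0.600 and gets 2.29. For 15 d she has no better number than his, so I commit to her 2.29 early and his 0.518 late.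

The forecast reads 1 at 8.0 min, lower than my figure, and 0.5 at 15 d, on the ground that “Halving the second nucleophile then doubles the ratio”.

The flask gives 2.42 at 8.0 min and 0.510 at 15 d, when it holds 68.4 % of its charge as side product.

    substrate → intermediate (k = 3.77 × 10⁻⁵ s⁻¹)
    first nucleophile + intermediate → target (k = 0.932 M⁻¹ s⁻¹)
    second nucleophile + intermediate → other capture product (k = 0.219 M⁻¹ s⁻¹)
    target → over-reaction product (k = 6.42 × 10⁻⁸ s⁻¹)
    substrate + target → side product (k = 0.0111 M⁻¹ s⁻¹)

With 7.5 mM of first nucleophile, the selectivity factor gives 0.572 at 8.0 min, and that neighbouring flask gives 0.605.

The runs are simulated with constants of no real substance.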